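**Retrosynthetic overview**

1. Target 32 comes from hexabenzyl ether 31 by global hydrogenolysis.
2. 31 comes from β-silyloxy ester 27 and 3,5-bis(benzyloxy)benzyne (from 5): one fluoride-triggered annulation makes O1–C8a and C4–C4a and closes the pyranone ring (ring C) onto an intact ring A.
3. Enabling feature: O1–C2–C3–C4 is a β-oxy acyl unit, and the 5-oxygen of ring A sits ortho to C4a and meta to C8a. An alkoxy group in that position on a benzyne makes C8a the electrophilic carbon and C4a the carbanion that is acylated.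
4. 27 comes from aldehyde 20 by an auxiliary-controlled anti glycolate aldol, which sets C2 and C3 of the flavanonol with the 3-oxygen already benzylated.
5. 20 comes from phenol 10 and ynoate 9 by oxa-Michael addition and imine-directed rhodium C–H alkylation. The dihydrofuran ring is formed first, the pyranone ring last.

Key step: step 14

Assumption 1: in step 6 the (S)-enantiomer of 1-aminoindane is taken to induce the 2R configuration of the dihydrofuran ring; if the sense of induction is the opposite one, the R amine is used and nothing else changes.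

Assumption 2: in step 11 the (S)-4-benzyl auxiliary is taken to give the 2R,3R anti adduct; if it gives the mirror-image pair of centres, the R auxiliary is used and nothing else changes.

Abbreviation: Ar = (2R,3S)-7-(benzyloxy)-2-[4-(benzyloxy)-3-methoxyphenyl]-3-[(benzyloxy)methyl]-2,3-dihydro-1-benzofuran-4-yl, the aryl group of aldehyde 20.

**Route**

Step 1
Reactants: 1 3,5-bis(benzyloxy)phenol
Product: 2 3,5-bis(benzyloxy)-2-bromophenol
Conditions: NBS (1.0 equiv), i-Pr2NH (10 mol %), CH2Cl2, 0 °C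
Reagents that add atoms: N-bromosuccinimide, O=C1CCC(=O)N1Br
Why: Amine-catalysed ortho-selective electrophilic bromination of a phenol, in which the N-bromoamine is delivered through a hydrogen bond to one of the two equivalent positions next to the hydroxyl group.

Step 2
Reactants: 2 3,5-bis(benzyloxy)-2-bromophenol
Product: 5 3,5-bis(benzyloxy)-2-(trimethylsilyl)phenyl trifluoromethanesulfonate, via trimethylsilyl ether 3 (not isolated), via lithium phenoxide 4 (not isolated)
Conditions: HMDS, THF, 70 °C, then evaporation; n-BuLi, THF, −100 °C; Tf2O, −100 to −78 °C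
Reagents that add atoms: hexamethyldisilazane, C[Si](C)(C)N[Si](C)(C)C; triflic anhydride, O=S(=O)(OS(=O)(=O)C(F)(F)F)C(F)(F)F
Why: Standard entry to a 2-(trimethylsilyl)aryl triflate by O-silylation, bromine–lithium exchange, retro-Brook shift of silicon from oxygen to carbon and triflation of the resulting phenoxide.

Step 3
Reactants: 6 4-(benzyloxy)-3-methoxybenzaldehyde
Product: 7 1-(benzyloxy)-4-(2,2-dibromoethenyl)-2-methoxybenzene
Conditions: CBr4 (2 equiv), PPh3 (4 equiv), CH2Cl2, 0 °C
Reagents that add atoms: carbon tetrabromide, BrC(Br)(Br)Br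
Why: First stage of the Corey–Fuchs reaction, a Wittig-type olefination of the aldehyde with the dibromomethylene ylide.

Step 4
Reactants: 7 1-(benzyloxy)-4-(2,2-dibromoethenyl)-2-methoxybenzene
Product: 9 methyl 3-[4-(benzyloxy)-3-methoxyphenyl]prop-2-ynoate, via lithium acetylide 8 (not isolated)
Conditions: n-BuLi (2.1 equiv), THF, −78 °C; ClCO2Me, −78 °C to rt
Reagents that add atoms: methyl chloroformate, COC(=O)Cl
Why: Second stage of the Corey–Fuchs reaction (bromine–lithium exchange and Fritsch–Buttenberg–Wiechell rearrangement to the alkynyllithium) followed by C-acylation with the chloroformate.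

Step 5
Reactants: 9 methyl 3-[4-(benzyloxy)-3-methoxyphenyl]prop-2-ynoate; 10 4-(benzyloxy)-3-hydroxybenzaldehyde
Product: 11 methyl (Z)-3-[2-(benzyloxy)-5-formylphenoxy]-3-[4-(benzyloxy)-3-methoxyphenyl]prop-2-enoate
Conditions: K2CO3 (0.5 equiv), DMF, 80 °C
Reagents that add atoms: none
Why: Base-mediated oxa-Michael addition of the phenoxide to the ynoate at the aryl-bearing carbon, anti addition being expected to give mainly the Z enol ether, which is purified to one geometry.

Step 6
Reactants: 11 methyl (Z)-3-[2-(benzyloxy)-5-formylphenoxy]-3-[4-(benzyloxy)-3-methoxyphenyl]prop-2-enoate; 12 (S)-1-aminoindane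
Product: 15 methyl (2R,3S)-7-(benzyloxy)-2-[4-(benzyloxy)-3-methoxyphenyl]-4-formyl-2,3-dihydro-1-benzofuran-3-carboxylate (cis isomer), via aldimine 13 (not isolated), via cyclized aldimine 14 (not isolated)
Conditions: 12, MgSO4, toluene, rt; [RhCl(coe)2]2 (10 mol %, coe = cyclooctene), (dicyclohexylphosphino)ferrocene FcPCy2 (30 mol %), toluene, 75 °C; 1 M HCl, THF, rt
Reagents that add atoms: water, O
Why: Imine-directed C–H activation by a monovalent rhodium catalyst at the C–H bond between the imine and the aryloxy group, then intramolecular syn hydroarylation of the tethered enoate (a cyclization with close precedent on the dimethoxy analogue of this substrate); the chiral N-substituent sets the O-bearing benzylic centre as 2R, syn addition to the Z alkene makes the product cis, and any minor enantiomer should be removable by crystallization here or as a diastereomer after step 11.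

Step 7
Reactants: 15 methyl (2R,3S)-7-(benzyloxy)-2-[4-(benzyloxy)-3-methoxyphenyl]-4-formyl-2,3-dihydro-1-benzofuran-3-carboxylate
Product: 17 methyl (2R,3R)-7-(benzyloxy)-2-[4-(benzyloxy)-3-methoxyphenyl]-4-(dimethoxymethyl)-2,3-dihydro-1-benzofuran-3-carboxylate (trans isomer), via cis acetal ester 16 (not isolated)
Conditions: HC(OMe)3, p-TsOH (5 mol %), MeOH, rt; then NaOMe (2 equiv), MeOH, rt
Reagents that add atoms: trimethyl orthoformate, COC(OC)OC; methanol, CO
Why: Acid-catalysed acetalization masks the aldehyde, and methoxide then equilibrates the centre alpha to the ester (C3) to the thermodynamically favoured 2,3-trans arrangement while the ether-bearing C2 is untouched.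

Step 8
Reactants: 17 methyl (2R,3R)-7-(benzyloxy)-2-[4-(benzyloxy)-3-methoxyphenyl]-4-(dimethoxymethyl)-2,3-dihydro-1-benzofuran-3-carboxylate
Product: 18 [(2R,3S)-7-(benzyloxy)-2-[4-(benzyloxy)-3-methoxyphenyl]-4-(dimethoxymethyl)-2,3-dihydro-1-benzofuran-3-yl]methanol
Conditions: LiAlH4, THF, 0 °C
Reagents that add atoms: none
Why: Hydride reduction of the ester to the primary alcohol; acetal and benzyl ethers are inert, and the descriptor at C3 changes only because the substituent priorities change.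

Step 9
Reactants: 18 [(2R,3S)-7-(benzyloxy)-2-[4-(benzyloxy)-3-methoxyphenyl]-4-(dimethoxymethyl)-2,3-dihydro-1-benzofuran-3-yl]methanol
Product: 20 (2R,3S)-7-(benzyloxy)-2-[4-(benzyloxy)-3-methoxyphenyl]-3-[(benzyloxy)methyl]-2,3-dihydro-1-benzofuran-4-carbaldehyde, via benzyl ether acetal 19 (not isolated)
Conditions: NaH, BnBr, n-Bu4NI (cat.), DMF, 0 °C to rt; then 1 M HCl, THF, rt
Reagents that add atoms: benzyl bromide, BrCc1ccccc1; water, O
Why: Williamson etherification of the primary alkoxide followed by mild acid hydrolysis of the dimethyl acetal, which the cyclic benzylic ether and the benzyl ethers should tolerate at room temperature.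

Step 10
Reactants: 21 (S)-4-benzyl-1,3-oxazolidine-2-thione; 22 (benzyloxy)acetyl chloride
Product: 23 (S)-4-benzyl-3-[(benzyloxy)acetyl]-1,3-oxazolidine-2-thione
Conditions: Et3N, CH2Cl2, 0 °C
Reagents that add atoms: none
Why: N-acylation of the oxazolidinethione auxiliary with the acid chloride.

Step 11
Reactants: 23 (S)-4-benzyl-3-[(benzyloxy)acetyl]-1,3-oxazolidine-2-thione; 20 aldehyde ArCHO
Product: 25 (4S)-4-benzyl-3-[(2R,3R)-2-(benzyloxy)-3-hydroxy-3-Ar-propanoyl]-1,3-oxazolidine-2-thione, via titanium enolate 24 (not isolated)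
Conditions: TiCl4 (1.1 equiv), i-Pr2NEt (1.2 equiv), CH2Cl2, −78 °C; then 20 premixed with TiCl4 (2.5 equiv), CH2Cl2, −78 °C
Reagents that add atoms: none
Why: Anti-selective glycolate aldol in which the Z chlorotitanium enolate adds through an open transition state to the TiCl4-complexed aldehyde; the benzyl group of the auxiliary shields one enolate face (2R), the open transition state gives the anti relationship (3R), and reagent control is expected to override the remote dihydrofuran centres.

Step 12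
Reactants: 25 (4S)-4-benzyl-3-[(2R,3R)-2-(benzyloxy)-3-hydroxy-3-Ar-propanoyl]-1,3-oxazolidine-2-thione
Product: 26 methyl (2R,3R)-2-(benzyloxy)-3-hydroxy-3-Ar-propanoate
Conditions: MeOH, imidazole, CH2Cl2, rt
Reagents that add atoms: methanol, CO
Why: Imidazole-mediated methanolysis of the activated N-acyl oxazolidinethione under conditions too mild for retro-aldol cleavage or epimerization, with release of the auxiliary.

Step 13
Reactants: 26 methyl (2R,3R)-2-(benzyloxy)-3-hydroxy-3-Ar-propanoate
Product: 27 methyl (2R,3R)-2-(benzyloxy)-3-Ar-3-[(trimethylsilyl)oxy]propanoate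
Conditions: Me3SiCl, imidazole, CH2Cl2, 0 °C
Reagents that add atoms: chlorotrimethylsilane, C[Si](C)(C)Cl
Why: O-silylation of the secondary alcohol installs a fluoride-labile group that will later release the alkoxide without a proton source.

Step 14
Reactants: 27 methyl (2R,3R)-2-(benzyloxy)-3-Ar-3-[(trimethylsilyl)oxy]propanoate; 5 3,5-bis(benzyloxy)-2-(trimethylsilyl)phenyl trifluoromethanesulfonate
Product: 31 (2R,3R)-3,5,7-tris(benzyloxy)-2-Ar-2,3-dihydro-4H-chromen-4-one, via cesium alkoxide 28 (not isolated), via aryne 29 (not isolated), via aryl cesium adduct 30 (not isolated)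
Conditions: 5 (2.5 equiv), CsF (6 equiv), THF, 65 °C
Reagents that add atoms: none
Why: Proposed new method: fluoride removes the O-silyl group of 27 and the C-silyl group of 5 in an aprotic medium, so that cesium alkoxide 28 meets aryne 29 with no O–H present; the alkoxide oxygen adds to the aryne carbon meta to the neighbouring benzyloxy group (the future C8a), which places the carbanion on the carbon ortho to that oxygen (the future C4a, adduct 30), and this carbanion attacks the methyl ester and expels methoxide. The closest known reaction type is the fluoride-mediated annulation of salicylate esters with 2-(trimethylsilyl)aryl triflates to xanthones (O-arylation followed by anionic acylation), extended here from a phenoxide to a secondary alkoxide released from its silyl ether. The pyranone ring closes by 6-exo-trig acyl substitution of the aryl anion on the ester carbonyl, and it is the only ring formed. No stereocentre is created: C2 and C3 come from the aldol of step 11, no bond to either is made or broken, and the 2,3-trans diequatorial product is also the thermodynamic one should C3 enolize. The step needs regioselective addition, secured by the benzyloxy group next to the aryne bond, which as in 3-alkoxybenzynes directs the nucleophile to the remote aryne carbon, and it needs acylation to beat protonation of the aryl anion, secured by the proton-free alkoxide source and the six-membered transition state; the excess of 5 also scavenges the methoxide.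

Step 15
Reactants: 31 (2R,3R)-3,5,7-tris(benzyloxy)-2-Ar-2,3-dihydro-4H-chromen-4-one
Product: 32 (2R,3R)-3,5,7-trihydroxy-2-[(2R,3S)-7-hydroxy-2-(4-hydroxy-3-methoxyphenyl)-3-(hydroxymethyl)-2,3-dihydro-1-benzofuran-4-yl]-2,3-dihydro-4H-chromen-4-one
Conditions: H2 (1 atm), Pd/C, THF/MeOH, rt, stopped at full debenzylation
Reagents that add atoms: none
Why: Neutral catalytic hydrogenolysis of the six benzyl ethers, under which the base- and acid-sensitive flavanonol centres are not epimerized.

**Compound list**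

1 | 3,5-bis(benzyloxy)phenol | Oc1cc(OCc2ccccc2)cc(OCc2ccccc2)c1 | starting material
2 | 3,5-bis(benzyloxy)-2-bromophenol | Oc1cc(OCc2ccccc2)cc(OCc2ccccc2)c1Br | intermediate
3 | [3,5-bis(benzyloxy)-2-bromophenoxy]trimethylsilane | C[Si](C)(C)Oc1cc(OCc2ccccc2)cc(OCc2ccccc2)c1Br | intermediate
4 | lithium 3,5-bis(benzyloxy)-2-(trimethylsilyl)phenoxide | [Li+].[O-]c1cc(OCc2ccccc2)cc(OCc2ccccc2)c1[Si](C)(C)C | intermediate
5 | 3,5-bis(benzyloxy)-2-(trimethylsilyl)phenyl trifluoromethanesulfonate | C[Si](C)(C)c1c(OS(=O)(=O)C(F)(F)F)cc(OCc2ccccc2)cc1OCc1ccccc1 | intermediate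
6 | 4-(benzyloxy)-3-methoxybenzaldehyde | COc1cc(C=O)ccc1OCc1ccccc1 | starting material
7 | 1-(benzyloxy)-4-(2,2-dibromoethenyl)-2-methoxybenzene | COc1cc(C=C(Br)Br)ccc1OCc1ccccc1 | intermediate
8 | lithium [4-(benzyloxy)-3-methoxyphenyl]acetylide | [Li+].[C-]#Cc1ccc(OCc2ccccc2)c(OC)c1 | intermediate
9 | methyl 3-[4-(benzyloxy)-3-methoxyphenyl]prop-2-ynoate | COC(=O)C#Cc1ccc(OCc2ccccc2)c(OC)c1 | intermediate
10 | 4-(benzyloxy)-3-hydroxybenzaldehyde | O=Cc1ccc(OCc2ccccc2)c(O)c1 | starting material
11 | methyl (Z)-3-[2-(benzyloxy)-5-formylphenoxy]-3-[4-(benzyloxy)-3-methoxyphenyl]prop-2-enoate | COC(=O)/C=C(\Oc1cc(C=O)ccc1OCc1ccccc1)c1ccc(OCc2ccccc2)c(OC)c1 | intermediate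
12 | (S)-1-aminoindane | N[C@H]1CCc2ccccc21 | starting material
13 | (E)-N-[(S)-indan-1-yl] aldimine of 11 | COC(=O)/C=C(\Oc1cc(/C=N/[C@H]2CCc3ccccc32)ccc1OCc1ccccc1)c1ccc(OCc2ccccc2)c(OC)c1 | intermediate
14 | (E)-N-[(S)-indan-1-yl] aldimine of cis ester 15 | COc1cc([C@@H]2Oc3c(OCc4ccccc4)ccc(/C=N/[C@H]4CCc5ccccc54)c3[C@@H]2C(=O)OC)ccc1OCc1ccccc1 | intermediate
15 | methyl (2R,3S)-7-(benzyloxy)-2-[4-(benzyloxy)-3-methoxyphenyl]-4-formyl-2,3-dihydro-1-benzofuran-3-carboxylate (cis) | COc1cc([C@@H]2Oc3c(OCc4ccccc4)ccc(C=O)c3[C@@H]2C(=O)OC)ccc1OCc1ccccc1 | intermediate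
16 | methyl (2R,3S)-7-(benzyloxy)-2-[4-(benzyloxy)-3-methoxyphenyl]-4-(dimethoxymethyl)-2,3-dihydro-1-benzofuran-3-carboxylate (cis) | COc1cc([C@@H]2Oc3c(OCc4ccccc4)ccc(C(OC)OC)c3[C@@H]2C(=O)OC)ccc1OCc1ccccc1 | intermediate
17 | methyl (2R,3R)-7-(benzyloxy)-2-[4-(benzyloxy)-3-methoxyphenyl]-4-(dimethoxymethyl)-2,3-dihydro-1-benzofuran-3-carboxylate (trans) | COc1cc([C@@H]2Oc3c(OCc4ccccc4)ccc(C(OC)OC)c3[C@H]2C(=O)OC)ccc1OCc1ccccc1 | intermediate
18 | [(2R,3S)-7-(benzyloxy)-2-[4-(benzyloxy)-3-methoxyphenyl]-4-(dimethoxymethyl)-2,3-dihydro-1-benzofuran-3-yl]methanol | COc1cc([C@@H]2Oc3c(OCc4ccccc4)ccc(C(OC)OC)c3[C@H]2CO)ccc1OCc1ccccc1 | intermediate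
19 | (2R,3S)-7-(benzyloxy)-2-[4-(benzyloxy)-3-methoxyphenyl]-3-[(benzyloxy)methyl]-4-(dimethoxymethyl)-2,3-dihydro-1-benzofuran | COc1cc([C@@H]2Oc3c(OCc4ccccc4)ccc(C(OC)OC)c3[C@H]2COCc2ccccc2)ccc1OCc1ccccc1 | intermediate
20 | (2R,3S)-7-(benzyloxy)-2-[4-(benzyloxy)-3-methoxyphenyl]-3-[(benzyloxy)methyl]-2,3-dihydro-1-benzofuran-4-carbaldehyde (ArCHO) | COc1cc([C@@H]2Oc3c(OCc4ccccc4)ccc(C=O)c3[C@H]2COCc2ccccc2)ccc1OCc1ccccc1 | intermediate
21 | (S)-4-benzyl-1,3-oxazolidine-2-thione | S=C1N[C@@H](Cc2ccccc2)CO1 | starting material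
22 | (benzyloxy)acetyl chloride | O=C(Cl)COCc1ccccc1 | starting material
23 | (S)-4-benzyl-3-[(benzyloxy)acetyl]-1,3-oxazolidine-2-thione | O=C(COCc1ccccc1)N1[C@@H](Cc2ccccc2)COC1=S | intermediate
24 | trichlorotitanium (Z)-enolate of 23 | Cl[Ti](Cl)(Cl)O/C(=C\OCc1ccccc1)N1[C@@H](Cc2ccccc2)COC1=S | intermediate
25 | (4S)-4-benzyl-3-[(2R,3R)-2-(benzyloxy)-3-hydroxy-3-Ar-propanoyl]-1,3-oxazolidine-2-thione | COc1cc([C@@H]2Oc3c(OCc4ccccc4)ccc([C@@H](O)[C@@H](OCc4ccccc4)C(=O)N4[C@@H](Cc5ccccc5)COC4=S)c3[C@H]2COCc2ccccc2)ccc1OCc1ccccc1 | intermediate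
26 | methyl (2R,3R)-2-(benzyloxy)-3-hydroxy-3-Ar-propanoate | COc1cc([C@@H]2Oc3c(OCc4ccccc4)ccc([C@@H](O)[C@@H](OCc4ccccc4)C(=O)OC)c3[C@H]2COCc2ccccc2)ccc1OCc1ccccc1 | intermediate
27 | methyl (2R,3R)-2-(benzyloxy)-3-Ar-3-[(trimethylsilyl)oxy]propanoate | COc1cc([C@@H]2Oc3c(OCc4ccccc4)ccc([C@@H](O[Si](C)(C)C)[C@@H](OCc4ccccc4)C(=O)OC)c3[C@H]2COCc2ccccc2)ccc1OCc1ccccc1 | intermediate
28 | cesium alkoxide of 26 | COc1cc([C@@H]2Oc3c(OCc4ccccc4)ccc([C@@H]([O-])[C@@H](OCc4ccccc4)C(=O)OC)c3[C@H]2COCc2ccccc2)ccc1OCc1ccccc1.[Cs+] | intermediate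
29 | 3,5-bis(benzyloxy)benzyne | C1#CC(OCc2ccccc2)=CC(OCc2ccccc2)=C1 | intermediate
30 | aryl cesium adduct, methyl (2R,3R)-2-(benzyloxy)-3-Ar-3-[3,5-bis(benzyloxy)-2-cesiophenoxy]propanoate | COc1cc([C@@H]2Oc3c(OCc4ccccc4)ccc([C@@H](Oc4cc(OCc5ccccc5)cc(OCc5ccccc5)[c-]4)[C@@H](OCc4ccccc4)C(=O)OC)c3[C@H]2COCc2ccccc2)ccc1OCc1ccccc1.[Cs+] | intermediate
31 | (2R,3R)-3,5,7-tris(benzyloxy)-2-Ar-2,3-dihydro-4H-chromen-4-one | COc1cc([C@@H]2Oc3c(OCc4ccccc4)ccc([C@H]4Oc5cc(OCc6ccccc6)cc(OCc6ccccc6)c5C(=O)[C@@H]4OCc4ccccc4)c3[C@H]2COCc2ccccc2)ccc1OCc1ccccc1 | intermediate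
32 | (2R,3R)-3,5,7-trihydroxy-2-[(2R,3S)-7-hydroxy-2-(4-hydroxy-3-methoxyphenyl)-3-(hydroxymethyl)-2,3-dihydro-1-benzofuran-4-yl]-2,3-dihydro-4H-chromen-4-one | COc1cc([C@@H]2Oc3c(O)ccc([C@H]4Oc5cc(O)cc(O)c5C(=O)[C@@H]4O)c3[C@H]2CO)ccc1O | target

**Step count and risks**

Total step count: 15. Longest linear sequence: 12 steps (steps 3 to 9 and 11 to 15, from compound 6).

Steps most likely to fail:

1. Step 14 (key step, proposed method). The cesium alkoxide may fragment by retro-aldol cleavage before it is arylated. The aryl anion may be protonated instead of acylated, which stops at the open aryl ether. Fluoride basicity may enolize C3 of the product and open the pyranone ring by beta-elimination, which would scramble C2.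
Fallback with known chemistry, setting out from 25 and returning at 31: the auxiliary of 25 is displaced with MeNH(OMe)·HCl and imidazole (CH2Cl2, rt) to give the Weinreb amide F1, and its hydroxyl group is silylated (Et3SiCl, imidazole, DMF) to the triethylsilyl ether F2. In parallel, 1,3,5-trifluorobenzene is taken through two aromatic substitutions with BnOH and NaH (NMP, 80 °C) to 1,3-bis(benzyloxy)-5-fluorobenzene F3, which NBS (MeCN, 0 °C) brominates para to one benzyloxy group to give 2-bromo-1,5-bis(benzyloxy)-3-fluorobenzene F4. Bromine–lithium exchange on F4 (n-BuLi, THF, −78 °C) and addition of F2 give the 2-fluoroaryl ketone F5. n-Bu4NF (THF, 0 °C) then removes the silyl group, and the alkoxide closes the pyranone ring by intramolecular nucleophilic aromatic substitution of the fluoride ortho to the ketone, which gives 31.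

2. Step 11 (anti glycolate aldol). Facial selectivity may be poor if the resident dihydrofuran centres and the ortho substituent work against the auxiliary, the anti preference of the open transition state may erode, and the excess TiCl4 may ionize the cyclic benzylic ether.
Fallback with known chemistry, setting out from 20 and returning at 26: a Mukaiyama aldol under control of a chiral tin Lewis acid replaces the auxiliary. Acid chloride 22 is converted with EtSH and Et3N to S-ethyl (benzyloxy)ethanethioate F6, and enolization with LiN(i-Pr)2 and Me3SiCl (THF, −78 °C) gives the (Z)-silyl ketene thioacetal F7. Aldehyde 20 and F7 are combined with Sn(OTf)2, n-Bu2Sn(OAc)2 and the enantiomer of 1-methyl-2-[(naphthalen-1-ylamino)methyl]pyrrolidine that leads to the 2R,3R adduct (CH2Cl2, −78 °C) to give the anti thioester F8. Silver-assisted methanolysis (AgOCOCF3, MeOH) then gives 26.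

3. Step 15 (global hydrogenolysis). Over-reduction may cleave the two ring benzylic C–O bonds (C2–O of the dihydrofuran and C2–O1 of the pyranone) or reduce the ketone before the two aliphatic benzyl ethers are gone.
Fallback with known chemistry, setting out from 31 and returning at 32: the benzyl ethers are cleaved by a Lewis acid in place of hydrogen, with BCl3 and pentamethylbenzene as benzyl cation scavenger (CH2Cl2, −78 °C). No new compound is made on the way.

**Further compounds**

F1 | step 14 | (2R,3R)-2-(benzyloxy)-3-hydroxy-N-methoxy-N-methyl-3-Ar-propanamide | COc1cc([C@@H]2Oc3c(OCc4ccccc4)ccc([C@@H](O)[C@@H](OCc4ccccc4)C(=O)N(C)OC)c3[C@H]2COCc2ccccc2)ccc1OCc1ccccc1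
F2 | step 14 | (2R,3R)-2-(benzyloxy)-N-methoxy-N-methyl-3-Ar-3-[(triethylsilyl)oxy]propanamide | COc1cc([C@@H]2Oc3c(OCc4ccccc4)ccc([C@@H](O[Si](CC)(CC)CC)[C@@H](OCc4ccccc4)C(=O)N(C)OC)c3[C@H]2COCc2ccccc2)ccc1OCc1ccccc1
F3 | step 14 | 1,3-bis(benzyloxy)-5-fluorobenzene | Fc1cc(OCc2ccccc2)cc(OCc2ccccc2)c1
F4 | step 14 | 2-bromo-1,5-bis(benzyloxy)-3-fluorobenzene | Fc1cc(OCc2ccccc2)cc(OCc2ccccc2)c1Br
F5 | step 14 | (2R,3R)-2-(benzyloxy)-1-[2,4-bis(benzyloxy)-6-fluorophenyl]-3-Ar-3-[(triethylsilyl)oxy]propan-1-one | COc1cc([C@@H]2Oc3c(OCc4ccccc4)ccc([C@@H](O[Si](CC)(CC)CC)[C@@H](OCc4ccccc4)C(=O)c4c(F)cc(OCc5ccccc5)cc4OCc4ccccc4)c3[C@H]2COCc2ccccc2)ccc1OCc1ccccc1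
F6 | step 11 | S-ethyl (benzyloxy)ethanethioate | CCSC(=O)COCc1ccccc1
F7 | step 11 | (Z)-{[2-(benzyloxy)-1-(ethylsulfanyl)ethenyl]oxy}trimethylsilane | CCS/C(O[Si](C)(C)C)=C\OCc1ccccc1
F8 | step 11 | S-ethyl (2R,3R)-2-(benzyloxy)-3-hydroxy-3-Ar-propanethioate | COc1cc([C@@H]2Oc3c(OCc4ccccc4)ccc([C@@H](O)[C@@H](OCc4ccccc4)C(=O)SCC)c3[C@H]2COCc2ccccc2)ccc1OCc1ccccc1
F0 | step 15 | none | none
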